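**Plan**

1. Retrosynthetic cuts, in order: the two O-benzyl groups; the C4–H bond (hydrogenation of a 4-methylidene); the ring bond C3–C4; the ether bond C2–O1; then C5–C(alkyne) and C2=C3, which leads back to one aldehyde, O-benzylsyringaldehyde, plus two two-carbon units.
2. Enabling feature: in the oxolane (O1, C2–C5), C3 and C4 are CH(CH3) carbons held 1,6 to each other through O1. They are therefore the internal carbons of a vinyl and an ethynyl group on a bis-benzylic ether, and C2 and C5 are the same aryl carbinol carbon in opposite configurations (2S,5R, aryl groups cis).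
3. Forward order: a propargylic alcohol and a cinnamyl carbonate are joined at O1, then the only new ring, the oxolane, is closed at C3–C4 by palladium hydride reductive enyne cyclization. The benzene rings are bought.
4. Stereochemistry: C5 from catalytic asymmetric alkynylation; C2 from the iridium catalyst in the allylic etherification; C3 (methyl trans to the C2 aryl) by 1,2-induction in the ring closure; C4 (methyl cis to the C5 aryl, trans to the C3 methyl) by hydrogenation of the exocyclic alkene from the face opposite the two cis aryl groups.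
5. Locants used throughout: O1, C2 (S, aryl), C3 (S, methyl), C4 (S, methyl), C5 (R, aryl); Ar = 4-(benzyloxy)-3,5-dimethoxyphenyl.

Key step: step 8

Assumption: the sense of induction of (R,R)-ProPhenol (step 2) and of the (Sa,Sc,Sc)-phosphoramidite (step 6) is taken by analogy with related aryl aldehydes and cinnamyl carbonates; if either proves opposite, the mirror-image ligand is used and nothing else changes. Catalyst-bound species of catalytic cycles are described in the Why lines and carry no numbers.

**Route**

Step 1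
Reactants: 1 syringaldehyde (4-hydroxy-3,5-dimethoxybenzaldehyde)
Product: 2 4-(benzyloxy)-3,5-dimethoxybenzaldehyde
Conditions: BnBr, K2CO3, DMF, 60 °C
Reagents that add atoms: benzyl bromide, BrCc1ccccc1
Why: Williamson etherification of the acidic phenol (phenoxide SN2 on a benzylic bromide); benzyl is chosen because the last step removes it by hydrogenolysis.

Step 2
Reactants: 2 4-(benzyloxy)-3,5-dimethoxybenzaldehyde; 3 ethynyltrimethylsilane
Product: 5 (1S)-1-[4-(benzyloxy)-3,5-dimethoxyphenyl]-3-(trimethylsilyl)prop-2-yn-1-ol, via alkynylzinc 4 (not isolated)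
Conditions: Me2Zn, (R,R)-ProPhenol (10 mol %), Ph3P=O (20 mol %), toluene, 0 °C; aq NH4Cl
Reagents that add atoms: none
Why: Catalytic asymmetric alkynylation of an aryl aldehyde by an alkynylzinc formed in the flask, in which the dinuclear zinc–ProPhenol pocket selects the aldehyde face and so sets the future C5 (the descriptor is S here only because the silylalkynyl group outranks aryl).

Step 3
Reactants: 2 4-(benzyloxy)-3,5-dimethoxybenzaldehyde; 6 ethyl (triphenylphosphoranylidene)acetate
Product: 7 ethyl (2E)-3-[4-(benzyloxy)-3,5-dimethoxyphenyl]prop-2-enoate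
Conditions: toluene, 80 °C
Reagents that add atoms: none
Why: Wittig olefination with a stabilised ylide, which should give the E enoate.

Step 4
Reactants: 7 ethyl (2E)-3-[4-(benzyloxy)-3,5-dimethoxyphenyl]prop-2-enoate
Product: 8 (2E)-3-[4-(benzyloxy)-3,5-dimethoxyphenyl]prop-2-en-1-ol
Conditions: i-Bu2AlH (2.2 equiv), CH2Cl2, −78 °C; aq Rochelle salt
Reagents that add atoms: none
Why: 1,2-Reduction of a conjugated ester by an electrophilic aluminium hydride leaves the alkene and the aryl ethers untouched.

Step 5
Reactants: 8 (2E)-3-[4-(benzyloxy)-3,5-dimethoxyphenyl]prop-2-en-1-ol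
Product: 9 tert-butyl (2E)-3-[4-(benzyloxy)-3,5-dimethoxyphenyl]prop-2-en-1-yl carbonate
Conditions: Boc2O, DMAP (10 mol %), CH2Cl2, 0 °C to rt
Reagents that add atoms: di-tert-butyl dicarbonate, CC(C)(C)OC(=O)OC(=O)OC(C)(C)C
Why: DMAP-catalysed acylation of a primary allylic alcohol gives the linear carbonate, whose leaving group releases only the poorly nucleophilic tert-butoxide in the next step.

Step 6
Reactants: 5 (1S)-1-[4-(benzyloxy)-3,5-dimethoxyphenyl]-3-(trimethylsilyl)prop-2-yn-1-ol; 9 tert-butyl (2E)-3-[4-(benzyloxy)-3,5-dimethoxyphenyl]prop-2-en-1-yl carbonate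
Product: 12 [(3S)-3-Ar-3-{[(1S)-1-Ar-prop-2-en-1-yl]oxy}prop-1-yn-1-yl]trimethylsilane, via lithium alkoxide 10 (not isolated), via cuprous alkoxide 11 (not isolated)
Conditions: n-BuLi (1.0 equiv), THF, 0 °C; CuI (1.0 equiv), rt; then 9, [Ir(cod)Cl]2 (2 mol %), (Sa,Sc,Sc)-O,O'-(1,1'-binaphthyl-2,2'-diyl) N,N-bis(1-phenylethyl)phosphoramidite (4 mol %), THF, rt; aq NH4Cl
Reagents that add atoms: none
Why: Iridium-catalysed asymmetric allylic etherification, in which the cyclometalated iridium–phosphoramidite allyl complex from 9 is attacked by the soft cuprous alkoxide at the aryl-bearing terminus, so the branched ether forms and the ligand sets C2 (S) while the carbinol C–O bond of 5 is not touched.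

Step 7
Reactants: 12 [(3S)-3-Ar-3-{[(1S)-1-Ar-prop-2-en-1-yl]oxy}prop-1-yn-1-yl]trimethylsilane
Product: 13 (1R)-1-Ar-prop-2-yn-1-yl (1S)-1-Ar-prop-2-en-1-yl ether
Conditions: K2CO3 (0.2 equiv), MeOH/THF, rt
Reagents that add atoms: none
Why: Methoxide-mediated protodesilylation of the alkynylsilane frees the terminal alkyne without touching either stereocentre (the propargylic descriptor becomes R only through the change in CIP ranking).

Step 8
Reactants: 13 (1R)-1-Ar-prop-2-yn-1-yl (1S)-1-Ar-prop-2-en-1-yl ether
Product: 14 (2S,3S,5R)-2,5-bis[4-(benzyloxy)-3,5-dimethoxyphenyl]-3-methyl-4-methylideneoxolane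
Conditions: Pd2(dba)3·CHCl3 (2.5 mol %), P(o-tol)3 (10 mol %), AcOH (2 equiv), Et3SiH (5 equiv), toluene, rt
Reagents that add atoms: none
Why: Acetic acid adds oxidatively to zerovalent palladium to give H–Pd–OAc, which hydropalladates the terminal alkyne with Pd on the internal carbon (the future C4); the vinylpalladium then inserts the tethered vinyl group in a syn carbopalladation that forges C3–C4, and the primary alkylpalladium is reduced by Et3SiH (Si–H/Pd–OAc exchange, C–H reductive elimination) to the C3 methyl before β-hydride elimination can give a diene. The closest known reaction type is the palladium-catalysed reductive cyclization of 1,6-enynes with a silane and acetic acid, the reductive variant of enyne cycloisomerization, which tolerates oxygen in the three-atom tether. The only ring closed is the oxolane (O1, C2–C5), in 5-exo-trig mode by attack of C4 on C3. The new stereocentre C3 is controlled by the adjacent C2 stereocentre: in the envelope-like insertion transition state both aryl groups (cis, as fixed by the ether) sit pseudo-equatorial and the palladium-bearing CH2 turns away from the C2 aryl, so the methyl should end trans to that aryl (3S). The step needs chemoselectivity for the alkyne in the hydropalladation and for cyclization over simple alkyne reduction, secured by the terminal alkyne being the best acceptor for H–Pd–OAc and by the short ether tether that makes insertion fast, while the regiochemistry (Pd on the internal carbon) follows from chelation by the pendant alkene.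

Step 9
Reactants: 14 (2S,3S,5R)-2,5-bis[4-(benzyloxy)-3,5-dimethoxyphenyl]-3-methyl-4-methylideneoxolane
Product: 15 (2S,3S,4S,5R)-2,5-bis[4-(benzyloxy)-3,5-dimethoxyphenyl]-3,4-dimethyloxolane
Conditions: H2 (4 atm), RhCl(PPh3)3 (5 mol %), toluene/EtOH, rt
Reagents that add atoms: none
Why: Homogeneous syn hydrogenation of the 1,1-disubstituted alkene should occur on the face opposite the two cis aryl groups, so H reaches C4 from the side of the C3 methyl and the new methyl ends cis to the C5 aryl and trans to the C3 methyl (4S); this catalyst does not migrate the double bond into the ring and leaves the benzyl ethers intact.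

Step 10
Reactants: 15 (2S,3S,4S,5R)-2,5-bis[4-(benzyloxy)-3,5-dimethoxyphenyl]-3,4-dimethyloxolane
Product: 16 4,4'-[(2S,3S,4S,5R)-3,4-dimethyloxolane-2,5-diyl]bis(2,6-dimethoxyphenol), the target (equally (2R,3S,4S,5S) when numbered from the other end)
Conditions: H2 (1 atm), Pd/C (10 wt %), EtOAc, rt
Reagents that add atoms: none
Why: Hydrogenolysis of the two aryl benzyl ethers under neutral conditions, where the ring benzylic C–O bonds of the dialkyl ether should be much slower to cleave.

**Compound list**

1 | syringaldehyde (4-hydroxy-3,5-dimethoxybenzaldehyde) | COc1cc(C=O)cc(OC)c1O | starting material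
2 | 4-(benzyloxy)-3,5-dimethoxybenzaldehyde | COc1cc(C=O)cc(OC)c1OCc1ccccc1 | intermediate
3 | ethynyltrimethylsilane | C#C[Si](C)(C)C | starting material
4 | methyl[(trimethylsilyl)ethynyl]zinc (not isolated) | C[Zn]C#C[Si](C)(C)C | intermediate
5 | (1S)-1-[4-(benzyloxy)-3,5-dimethoxyphenyl]-3-(trimethylsilyl)prop-2-yn-1-ol | COc1cc([C@H](O)C#C[Si](C)(C)C)cc(OC)c1OCc1ccccc1 | intermediate
6 | ethyl (triphenylphosphoranylidene)acetate | CCOC(=O)C=P(c1ccccc1)(c1ccccc1)c1ccccc1 | starting material
7 | ethyl (2E)-3-[4-(benzyloxy)-3,5-dimethoxyphenyl]prop-2-enoate | CCOC(=O)/C=C/c1cc(OC)c(OCc2ccccc2)c(OC)c1 | intermediate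
8 | (2E)-3-[4-(benzyloxy)-3,5-dimethoxyphenyl]prop-2-en-1-ol | OC/C=C/c1cc(OC)c(OCc2ccccc2)c(OC)c1 | intermediate
9 | tert-butyl (2E)-3-[4-(benzyloxy)-3,5-dimethoxyphenyl]prop-2-en-1-yl carbonate | CC(C)(C)OC(=O)OC/C=C/c1cc(OC)c(OCc2ccccc2)c(OC)c1 | intermediate
10 | lithium (1S)-1-[4-(benzyloxy)-3,5-dimethoxyphenyl]-3-(trimethylsilyl)prop-2-yn-1-olate (not isolated) | [Li+].[O-][C@@H](c1cc(OC)c(OCc2ccccc2)c(OC)c1)C#C[Si](C)(C)C | intermediate
11 | cuprous (1S)-1-[4-(benzyloxy)-3,5-dimethoxyphenyl]-3-(trimethylsilyl)prop-2-yn-1-olate (not isolated) | [Cu+].[O-][C@@H](c1cc(OC)c(OCc2ccccc2)c(OC)c1)C#C[Si](C)(C)C | intermediate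
12 | [(3S)-3-Ar-3-{[(1S)-1-Ar-prop-2-en-1-yl]oxy}prop-1-yn-1-yl]trimethylsilane, Ar = 4-(benzyloxy)-3,5-dimethoxyphenyl | COc1cc([C@H](C=C)O[C@@H](c2cc(OC)c(OCc3ccccc3)c(OC)c2)C#C[Si](C)(C)C)cc(OC)c1OCc1ccccc1 | intermediate
13 | (1R)-1-Ar-prop-2-yn-1-yl (1S)-1-Ar-prop-2-en-1-yl ether, Ar = 4-(benzyloxy)-3,5-dimethoxyphenyl | COc1cc([C@H](C=C)O[C@@H](c2cc(OC)c(OCc3ccccc3)c(OC)c2)C#C)cc(OC)c1OCc1ccccc1 | intermediate
14 | (2S,3S,5R)-2,5-bis[4-(benzyloxy)-3,5-dimethoxyphenyl]-3-methyl-4-methylideneoxolane | COc1cc([C@H]2O[C@@H](c3cc(OC)c(OCc4ccccc4)c(OC)c3)C(=C)[C@@H]2C)cc(OC)c1OCc1ccccc1 | intermediate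
15 | (2S,3S,4S,5R)-2,5-bis[4-(benzyloxy)-3,5-dimethoxyphenyl]-3,4-dimethyloxolane | COc1cc([C@H]2O[C@@H](c3cc(OC)c(OCc4ccccc4)c(OC)c3)[C@@H](C)[C@@H]2C)cc(OC)c1OCc1ccccc1 | intermediate
16 | 4,4'-[(2S,3S,4S,5R)-3,4-dimethyloxolane-2,5-diyl]bis(2,6-dimethoxyphenol) | COc1cc([C@H]2O[C@@H](c3cc(OC)c(O)c(OC)c3)[C@@H](C)[C@@H]2C)cc(OC)c1O | target

**Count and risks**

Total step count: 10. Longest linear sequence: 9 steps (steps 1, 3, 4, 5, 6, 7, 8, 9, 10).

Steps most likely to fail:

Step 8. The vinylpalladium may be reduced by the silane before it inserts (simple alkyne reduction), the alkylpalladium may undergo β-hydride elimination to a diene, zerovalent palladium with acetic acid may ionize the allylic benzylic ether, or the insertion may show poor 2,3-trans selectivity. The fallback sets out from 13 and uses a tin-radical chain instead of a metal hydride. Bu3SnH with AIBN in toluene at 80 °C should add the stannyl radical to the alkyne terminus, and the resulting vinyl radical at C4 should close 5-exo onto the vinyl group (chair-like transition state, aryl pseudo-equatorial) to give tributyl{[(2S,4S,5S)-2,5-bis[4-(benzyloxy)-3,5-dimethoxyphenyl]-4-methyloxolan-3-ylidene]methyl}stannane F1 as an alkene-geometry mixture. Protodestannylation with anhydrous HCl (1 equiv) in CH2Cl2 at 0 °C would then return the route at 14.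

Step 6. The hindered and rather acidic propargylic cuprous alkoxide may attack the iridium allyl complex too slowly, the linear ether may compete, the alkoxide may cleave the C–Si bond, or catalyst control over C2 may be incomplete. The fallback forms the other ether bond (C5–O1) under catalyst control. From 9, iridium-catalysed allylic hydroxylation ([Ir(cod)Cl]2, the same phosphoramidite, KHCO3 as oxygen nucleophile) would give (1S)-1-[4-(benzyloxy)-3,5-dimethoxyphenyl]prop-2-en-1-ol F2. From 2, HC≡CMgBr in THF would give racemic 1-[4-(benzyloxy)-3,5-dimethoxyphenyl]prop-2-yn-1-ol F3, which Ac2O and DMAP would convert to 1-[4-(benzyloxy)-3,5-dimethoxyphenyl]prop-2-yn-1-yl acetate F4. Copper-catalysed enantioselective propargylic etherification of F4 with F2 (CuOTf·1/2C6H6, chiral pybox ligand, i-Pr2NEt, MeOH, low temperature), which runs through a copper allenylidene, would rejoin the route at 13 and make step 7 unnecessary.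

Step 9. Discrimination between the two faces of the hindered exocyclic alkene may be poor, or the hydrogenation may be slow enough for the double bond to migrate into the ring and erase C3 or C5. The fallback sets out from 14 and uses a bulky stoichiometric borane, whose approach is governed by sterics alone. 9-BBN in THF followed by NaOH/H2O2 should place boron on the terminal carbon and hydrogen on C4 from the face opposite the aryl groups, giving [(2R,3R,4S,5S)-2,5-bis[4-(benzyloxy)-3,5-dimethoxyphenyl]-4-methyloxolan-3-yl]methanol F5. TsCl in pyridine would give [(2R,3R,4S,5S)-2,5-bis[4-(benzyloxy)-3,5-dimethoxyphenyl]-4-methyloxolan-3-yl]methyl 4-methylbenzenesulfonate F6, and LiEt3BH in THF would reduce it to the methyl compound, returning the route at 15.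

**Further compounds**

F1 | step 8 | tributyl{[(2S,4S,5S)-2,5-bis[4-(benzyloxy)-3,5-dimethoxyphenyl]-4-methyloxolan-3-ylidene]methyl}stannane (alkene geometry not defined) | COc1cc([C@H]2O[C@@H](c3cc(OC)c(OCc4ccccc4)c(OC)c3)C(=C[Sn](CCCC)(CCCC)CCCC)[C@@H]2C)cc(OC)c1OCc1ccccc1
F2 | step 6 | (1S)-1-[4-(benzyloxy)-3,5-dimethoxyphenyl]prop-2-en-1-ol | COc1cc([C@H](C=C)O)cc(OC)c1OCc1ccccc1
F3 | step 6 | racemic 1-[4-(benzyloxy)-3,5-dimethoxyphenyl]prop-2-yn-1-ol | COc1cc(C(O)C#C)cc(OC)c1OCc1ccccc1
F4 | step 6 | racemic 1-[4-(benzyloxy)-3,5-dimethoxyphenyl]prop-2-yn-1-yl acetate | COc1cc(C(OC(C)=O)C#C)cc(OC)c1OCc1ccccc1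
F5 | step 9 | [(2R,3R,4S,5S)-2,5-bis[4-(benzyloxy)-3,5-dimethoxyphenyl]-4-methyloxolan-3-yl]methanol | COc1cc([C@H]2O[C@@H](c3cc(OC)c(OCc4ccccc4)c(OC)c3)[C@@H](CO)[C@@H]2C)cc(OC)c1OCc1ccccc1
F6 | step 9 | [(2R,3R,4S,5S)-2,5-bis[4-(benzyloxy)-3,5-dimethoxyphenyl]-4-methyloxolan-3-yl]methyl 4-methylbenzenesulfonate | COc1cc([C@H]2O[C@@H](c3cc(OC)c(OCc4ccccc4)c(OC)c3)[C@@H](COS(=O)(=O)c5ccc(C)cc5)[C@@H]2C)cc(OC)c1OCc1ccccc1
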